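**Plan**

- **Numbering (each half as a naphthalen-1(4H)-one).** C1 is the ketone on fusion carbon C8a, C2 the bridge carbon, C3 the enol carbon, and C4 the CMe2 carbon on fusion carbon C4a. C5 bears H, C6 OH, C7 acetyl and C8 OH. Ring A is the arene, ring B the enolised dione, and primes mark the second half.
- **Retrosynthetic cuts.** The four phenols are masked as methyl ethers, C1/C1' go back to CH2, and the C7/C7' acetyl bonds are cut. Next C4–C4a and C4'–C4a' are cut together, then C1–C2 and C1'–C2'. Last come the C3–C4 and C3'–C4' bonds of a glutaric acid core that already holds C3–C2–CH2–C2'–C3'.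
- **Enabling feature.** In ring B the quaternary C4 lies alpha to the C3 carbonyl, so it is an enolate carbon. Its partner C4a in ring A is meta to the oxygens on C6 and C8, so only a halogen brought in with the arene can address it.
- **Forward order.** The chain is made first (steps 1–2) and the ring A units next (steps 3–5). They are attached at C2/C2' (step 6), and both B rings close at once (step 7). The C7 acetyls (step 8), the C1 oxygens (step 9) and the free phenols (step 10) follow.
- **Stereochemistry.** The target has no stereocentre. C2/C2' are stereocentres only between steps 6 and 9, arise without control, and vanish when the 1,3-diones enolise.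

Key step: step 7

Assumption: every intermediate with stereocentres at C2 and C2' forms as a mixture of the meso and racemic diastereomers (the meso form is drawn). The 1,3-diones are written as the C3-enol/C1-keto tautomer of the target drawing.

**Step 1**
Reactants: 1 glutaryl chloride
Product: 2 N1,N5-dimethoxy-N1,N5-dimethylpentanediamide
Conditions: MeNHOMe·HCl (2.2 equiv), Et3N (4.5 equiv), CH2Cl2, 0 °C → rt
Reagents that add atoms: N,O-dimethylhydroxylamine hydrochloride, CNOC.Cl
Why: Twofold N-acylation of the hydroxylamine by the acid chloride (Weinreb amide formation) gives a diacyl donor that, unlike the acid chloride, cannot over-add or collapse to an enol lactone in the next step.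

**Step 2**
Reactants: 2 N1,N5-dimethoxy-N1,N5-dimethylpentanediamide; 3 isopropylmagnesium chloride
Product: 5 2,8-dimethylnonane-3,7-dione, via bis(chloromagnesium) hemiaminal chelate 4 (not isolated)
Conditions: i-PrMgCl (2.6 equiv), THF, 0 °C → rt; then 1 M HCl
Reagents that add atoms: isopropylmagnesium chloride (3), CC(C)[Mg]Cl
Why: In this Weinreb ketone synthesis each five-membered magnesium chelate survives until the acidic quench, so exactly one isopropyl group is delivered per carbonyl.

**Step 3**
Reactants: 6 1-bromo-3,5-dimethoxybenzene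
Product: 8 2-bromo-4,6-dimethoxybenzaldehyde, via aryl iminium chloride 7 (not isolated)
Conditions: POCl3, DMF, 0 → 90 °C; then ice-water
Reagents that add atoms: N,N-dimethylformamide, CN(C)C=O; water, O
Why: Vilsmeier–Haack formylation should attack the position para to one methoxy group and ortho to the other (next to bromine) rather than the more crowded site between the two methoxy groups, which puts the future C8a beside the future C4a–Br.

**Step 4**
Reactants: 8 2-bromo-4,6-dimethoxybenzaldehyde
Product: 9 (2-bromo-4,6-dimethoxyphenyl)methanol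
Conditions: NaBH4, MeOH, 0 °C
Reagents that add atoms: none
Why: Borohydride reduction of an aryl aldehyde leaves the aryl bromide and the ethers untouched.

**Step 5**
Reactants: 9 (2-bromo-4,6-dimethoxyphenyl)methanol
Product: 10 1-bromo-2-(bromomethyl)-3,5-dimethoxybenzene
Conditions: PBr3, CH2Cl2, 0 °C; used crude at once
Reagents that add atoms: phosphorus tribromide, BrP(Br)Br
Why: Bromide substitutes the activated benzylic phosphite ester quickly at low temperature, and immediate use avoids self-alkylation of this electron-rich benzyl bromide.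

**Step 6**
Reactants: 5 2,8-dimethylnonane-3,7-dione; 10 1-bromo-2-(bromomethyl)-3,5-dimethoxybenzene (2.1 equiv)
Product: 12 4,6-bis(2-bromo-4,6-dimethoxybenzyl)-2,8-dimethylnonane-3,7-dione (meso form drawn), via dilithium bis-enolate 11 (not isolated)
Conditions: LiN(i-Pr)2 (2.2 equiv), THF, −78 °C; then 10, −78 → 0 °C
Reagents that add atoms: none
Why: In this kinetic enolate alkylation LiN(i-Pr)2 removes the less hindered methylene protons at C4 and C6 of 5 rather than the isopropyl methines, the 1,5-bis-enolate has no viable ring closure (C-attack would give a cyclobutanol), and each enolate carbon takes up the reactive benzylic bromide by SN2; the two new stereocentres form without control, which is harmless because step 9 erases them.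

**Step 7**
Reactants: 12 4,6-bis(2-bromo-4,6-dimethoxybenzyl)-2,8-dimethylnonane-3,7-dione
Product: 14 3,3'-methylenebis(5,7-dimethoxy-1,1-dimethyl-3,4-dihydronaphthalen-2(1H)-one) (meso form drawn), via monocyclised bromo ketone 13 (not isolated)
Conditions: Pd2(dba)3 (5 mol %), 2-dicyclohexylphosphino-2',4',6'-triisopropylbiphenyl (XPhos, 12 mol %), NaOt-Bu (3 equiv), toluene (0.02 M), 100 °C
Reagents that add atoms: none
Why: Zerovalent palladium inserts into a C4a–Br bond, NaOt-Bu equilibrates the C2 and C4 enolates of the adjacent ketone, the enolate displaces bromide on the metal, and C–C reductive elimination from the C4-bound seven-membered palladacycle (Pd, C4a, C8a, C1, C2, C3, C4) forms C4–C4a; the same cycle then runs on 13 to form C4'–C4a'. The closest known reaction type is the intramolecular palladium-catalysed ketone α-arylation (Buchwald–Hartwig–Miura arylation), which is established for 2-tetralone formation and for quaternary carbons from α,α-dialkyl enolates. Each ring B closes in a six-membered enolendo mode, with both enolate carbons C3 and C4 becoming ring members. No stereocentre is created, since C4 carries two methyl groups, and epimerisation of C2 and C2' by the base has no consequence. Site selectivity rests on ring size, because coupling at C2 would need a benzocyclobutene, while carbon- over oxygen-arylation (which would lead to a 4H-chromene) is favoured by the bulky electron-rich biaryl phosphine and by keeping C1 as a methylene, so that a simple ketone enolate and not a 1,3-diketonate meets the metal. Dilution holds back intermolecular coupling, and the crowded aldol between the two ketones is reversible and cannot dehydrate towards its quaternary α-carbon.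

**Step 8**
Reactants: 14 3,3'-methylenebis(5,7-dimethoxy-1,1-dimethyl-3,4-dihydronaphthalen-2(1H)-one)
Product: 15 3,3'-methylenebis(6-acetyl-5,7-dimethoxy-1,1-dimethyl-3,4-dihydronaphthalen-2(1H)-one) (acetyl on C7/C7' in target numbering; meso form drawn)
Conditions: AcCl (3 equiv), SnCl4 (5 equiv), CH2Cl2, −10 °C → rt
Reagents that add atoms: acetyl chloride, CC(=O)Cl
Why: Friedel–Crafts acylation is run while ring A is still at its most electron-rich, C7 is activated by both flanking methoxy groups, and the only other free position, C5, is shielded by the in-plane methyl of the C4 gem-dimethyl group, the same peri shielding that keeps acyl groups away from positions next to quaternary ring carbons in polyalkyl tetralins and indanes.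

**Step 9**
Reactants: 15 3,3'-methylenebis(6-acetyl-5,7-dimethoxy-1,1-dimethyl-3,4-dihydronaphthalen-2(1H)-one)
Product: 17 2,2'-methylenebis(7-acetyl-3-hydroxy-6,8-dimethoxy-4,4-dimethylnaphthalen-1(4H)-one), via bis(benzylic alcohol) 16 (not isolated)
Conditions: DDQ (4.4 equiv), AcOH–H2O 9:1, rt → 60 °C
Reagents that add atoms: water, O
Why: In this DDQ benzylic oxidation, hydride abstraction from C1–H (ortho to the C8 and para to the C6 methoxy group) gives a stabilised cation that water traps, the resulting alcohol is oxidised a second time, any C1=C2 enone or cyclic benzylic ether formed on the way should re-enter the same cation manifold in the acidic aqueous medium, and enolisation of the new 1,3-diones removes the C2/C2' stereocentres.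

**Step 10**
Reactants: 17 2,2'-methylenebis(7-acetyl-3-hydroxy-6,8-dimethoxy-4,4-dimethylnaphthalen-1(4H)-one)
Product: 18 2,2'-methylenebis(7-acetyl-3,6,8-trihydroxy-4,4-dimethylnaphthalen-1(4H)-one) (target)
Conditions: BBr3 (12 equiv), CH2Cl2, −78 °C → rt; then ice-water
Reagents that add atoms: none
Why: In this Lewis-acid aryl methyl ether cleavage all four methoxy groups sit ortho to a carbonyl that assists by chelation, bromide removes each methyl by SN2, and the low temperature should keep the methylene-bridged bis-enol from cyclodehydrating to a pyran.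

**Compound list**

1 | glutaryl chloride (pentanedioyl dichloride) | O=C(Cl)CCCC(=O)Cl | starting material
2 | N1,N5-dimethoxy-N1,N5-dimethylpentanediamide | CON(C)C(=O)CCCC(=O)N(C)OC | intermediate
3 | isopropylmagnesium chloride | CC(C)[Mg]Cl | starting material
4 | bis(chloromagnesium) hemiaminal chelate of 2 with two isopropyl groups added (not isolated; stereocentres undefined) | CC(C)C(O[Mg]Cl)(CCCC(O[Mg]Cl)(C(C)C)N(C)OC)N(C)OC | intermediate
5 | 2,8-dimethylnonane-3,7-dione | CC(C)C(=O)CCCC(=O)C(C)C | intermediate
6 | 1-bromo-3,5-dimethoxybenzene | COc1cc(Br)cc(OC)c1 | starting material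
7 | (2-bromo-4,6-dimethoxybenzylidene)dimethyliminium chloride (not isolated) | COc1cc(Br)c(C=[N+](C)C)c(OC)c1.[Cl-] | intermediate
8 | 2-bromo-4,6-dimethoxybenzaldehyde | COc1cc(Br)c(C=O)c(OC)c1 | intermediate
9 | (2-bromo-4,6-dimethoxyphenyl)methanol | COc1cc(Br)c(CO)c(OC)c1 | intermediate
10 | 1-bromo-2-(bromomethyl)-3,5-dimethoxybenzene | COc1cc(Br)c(CBr)c(OC)c1 | intermediate
11 | dilithium 2,8-dimethylnona-3,6-diene-3,7-diolate (not isolated; enolate geometry undefined) | CC(C)C([O-])=CCC=C([O-])C(C)C.[Li+].[Li+] | intermediate
12 | 4,6-bis(2-bromo-4,6-dimethoxybenzyl)-2,8-dimethylnonane-3,7-dione (meso form drawn; formed together with the racemic form) | COc1cc(OC)c(C[C@H](C[C@H](Cc2c(Br)cc(OC)cc2OC)C(=O)C(C)C)C(=O)C(C)C)c(Br)c1 | intermediate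
13 | 3-[2-(2-bromo-4,6-dimethoxybenzyl)-4-methyl-3-oxopentyl]-5,7-dimethoxy-1,1-dimethyl-3,4-dihydronaphthalen-2(1H)-one (not isolated; relative configuration as in 12) | COc1cc(OC)c2c(c1)C(C)(C)C(=O)[C@@H](C[C@H](Cc1c(Br)cc(OC)cc1OC)C(=O)C(C)C)C2 | intermediate
14 | 3,3'-methylenebis(5,7-dimethoxy-1,1-dimethyl-3,4-dihydronaphthalen-2(1H)-one) (meso form drawn) | COc1cc(OC)c2c(c1)C(C)(C)C(=O)[C@@H](C[C@@H]1Cc3c(OC)cc(OC)cc3C(C)(C)C1=O)C2 | intermediate
15 | 3,3'-methylenebis(6-acetyl-5,7-dimethoxy-1,1-dimethyl-3,4-dihydronaphthalen-2(1H)-one) (meso form drawn) | COc1c(C(C)=O)c(OC)c2c(c1)C(C)(C)C(=O)[C@@H](C[C@@H]1Cc3c(OC)c(C(C)=O)c(OC)cc3C(C)(C)C1=O)C2 | intermediate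
16 | 3,3'-methylenebis(6-acetyl-4-hydroxy-5,7-dimethoxy-1,1-dimethyl-3,4-dihydronaphthalen-2(1H)-one) (not isolated; mixture of diastereomers, stereocentres undefined) | COc1cc2c(c(OC)c1C(C)=O)C(O)C(CC1C(O)c3c(OC)c(C(C)=O)c(OC)cc3C(C)(C)C1=O)C(=O)C2(C)C | intermediate
17 | 2,2'-methylenebis(7-acetyl-3-hydroxy-6,8-dimethoxy-4,4-dimethylnaphthalen-1(4H)-one) | CC(=O)c1c(OC)cc2c(c1OC)C(=O)C(CC1=C(O)C(C)(C)c3cc(OC)c(C(C)=O)c(OC)c3C1=O)=C(O)C2(C)C | intermediate
18 | 2,2'-methylenebis(7-acetyl-3,6,8-trihydroxy-4,4-dimethylnaphthalen-1(4H)-one) | CC(=O)c1c(O)cc2c(c1O)C(=O)C(CC1=C(O)C(C)(C)c3cc(O)c(C(C)=O)c(O)c3C1=O)=C(O)C2(C)C | target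

**Step count**

Total steps: 10. Longest linear sequence: 8 steps (steps 3–10, from 6).

**Steps most likely to fail**

**Step 9.** Proton loss from the benzylic cation may outrun capture by water. Once the enolised dione is present, further oxidation at the bridging methylene may also set in.

The fallback sets out from 15 and returns at 17, and it accepts the elimination instead of fighting it. DDQ in dry dioxane at reflux dehydrogenates C1–C2 and C1'–C2' to 3,3'-methylenebis(6-acetyl-5,7-dimethoxy-1,1-dimethylnaphthalen-2(1H)-one) F1. Copper-catalysed conjugate borylation (B2pin2, CuCl, DPEphos, NaOt-Bu, MeOH, THF, rt) places boron on the benzylic β-carbons. This gives 3,3'-methylenebis[6-acetyl-5,7-dimethoxy-1,1-dimethyl-4-(4,4,5,5-tetramethyl-1,3,2-dioxaborolan-2-yl)-3,4-dihydronaphthalen-2(1H)-one] F2. NaBO3·4H2O in THF–water converts both C–B bonds into C–OH and delivers 16, now isolated. Dess–Martin periodinane in CH2Cl2 then oxidises both β-hydroxy ketones to 17.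

**Step 7.** Three processes may erode the double closure:
- reduction of the aryl–palladium bond by β-hydride transfer from the methyl groups of the hindered enolate;
- oxygen- instead of carbon-arylation;
- stalling after the first ring closure while the free ketone undergoes aldol chemistry in hot alkoxide.

The fallback sets out from 10 and returns at 14. It runs the same bond formation on a monomer that holds one bromide and one ketone, and joins the halves afterwards. The kinetic lithium enolate of 3-methylbutan-2-one (LiN(i-Pr)2, THF, −78 °C) is alkylated with 10 to give 1-(2-bromo-4,6-dimethoxyphenyl)-4-methylpentan-3-one F3. Single α-arylation under the conditions of step 7 gives 5,7-dimethoxy-1,1-dimethyl-3,4-dihydronaphthalen-2(1H)-one F4. Half of this material undergoes Mannich-type α-methylenation (paraformaldehyde, diisopropylammonium trifluoroacetate, THF, reflux). The product is 5,7-dimethoxy-1,1-dimethyl-3-methylidene-3,4-dihydronaphthalen-2(1H)-one F5, which is used at once. Conjugate addition of the other half of F4 (LiN(i-Pr)2, THF, −78 °C) to F5 gives 14.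

**Step 8.** Acylation may take the wrong ring position or stop short because of crowding between the two methoxy groups. The Lewis acid may also cleave ethers partially.

The fallback sets out from 14 and returns at 15, and it moves the acylation to the free phenols, where small hydroxyl groups and chelation favour C7. BBr3 in CH2Cl2 gives 3,3'-methylenebis(5,7-dihydroxy-1,1-dimethyl-3,4-dihydronaphthalen-2(1H)-one) F6. AcOH with BF3·OEt2 at 80 °C (O-acylation, then Fries-type migration to the carbon between the two hydroxyl groups, held as a boron chelate until work-up) gives 3,3'-methylenebis(6-acetyl-5,7-dihydroxy-1,1-dimethyl-3,4-dihydronaphthalen-2(1H)-one) F7. Me2SO4 with K2CO3 in refluxing acetone methylates the four phenols again and gives 15.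

**Further compounds**

F1 | step 9 | 3,3'-methylenebis(6-acetyl-5,7-dimethoxy-1,1-dimethylnaphthalen-2(1H)-one) | COc1cc2c(c(OC)c1C(C)=O)C=C(CC1=Cc3c(OC)c(C(C)=O)c(OC)cc3C(C)(C)C1=O)C(=O)C2(C)C
F2 | step 9 | 3,3'-methylenebis[6-acetyl-5,7-dimethoxy-1,1-dimethyl-4-(4,4,5,5-tetramethyl-1,3,2-dioxaborolan-2-yl)-3,4-dihydronaphthalen-2(1H)-one] (mixture of diastereomers) | COc1cc2c(c(OC)c1C(C)=O)C(B3OC(C)(C)C(C)(C)O3)C(CC4C(B5OC(C)(C)C(C)(C)O5)c6c(OC)c(C(C)=O)c(OC)cc6C(C)(C)C4=O)C(=O)C2(C)C
F3 | step 7 | 1-(2-bromo-4,6-dimethoxyphenyl)-4-methylpentan-3-one | COc1cc(Br)c(CCC(=O)C(C)C)c(OC)c1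
F4 | step 7 | 5,7-dimethoxy-1,1-dimethyl-3,4-dihydronaphthalen-2(1H)-one | COc1cc(OC)c2c(c1)C(C)(C)C(=O)CC2
F5 | step 7 | 5,7-dimethoxy-1,1-dimethyl-3-methylidene-3,4-dihydronaphthalen-2(1H)-one | COc1cc(OC)c2c(c1)C(C)(C)C(=O)C(=C)C2
F6 | step 8 | 3,3'-methylenebis(5,7-dihydroxy-1,1-dimethyl-3,4-dihydronaphthalen-2(1H)-one) (meso form drawn) | Oc1cc(O)c2c(c1)C(C)(C)C(=O)[C@@H](C[C@@H]1Cc3c(O)cc(O)cc3C(C)(C)C1=O)C2
F7 | step 8 | 3,3'-methylenebis(6-acetyl-5,7-dihydroxy-1,1-dimethyl-3,4-dihydronaphthalen-2(1H)-one) (meso form drawn) | Oc1c(C(C)=O)c(O)c2c(c1)C(C)(C)C(=O)[C@@H](C[C@@H]1Cc3c(O)c(C(C)=O)c(O)cc3C(C)(C)C1=O)C2
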